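**Strategy.** Ring B is disconnected at C1–C2. C1 lies between ring A, para to the C6 methoxy group, and the pendant 3,5-dimethoxy-4-oxyphenyl ring, so a carbinol there ionizes easily to a diarylmethyl cation; the C9′ acetoxymethyl arm on neighbouring C2 can be stored as the vinyl group that an allylsilane leaves behind. One Lewis-acid step therefore forms C1–C2, closes ring B and sets C1 and C2 from the lone C3 centre through an all-equatorial chair. The precursor is a bis(benzyl ether) diarylmethanol whose ring A carries, ortho to the carbinol, a (2R,3Z)-2-(silyloxymethyl)-5-(trimethylsilyl)pent-3-enyl chain; its C3 centre comes from lipase desymmetrization of a prochiral 2-benzylpropane-1,3-diol.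

Key step: step 13

Numbering used throughout: C1 (aryl-bearing CH), C2 (carries C9′), C3 (carries C9), C4 (CH2), ring A = C4a–C8a (6-OMe, 7-OH); the target is (1S,2R,3R), all-trans.

Assumption: Burkholderia cepacia lipase acts on the pro-R CH2O arm of 2-(arylmethyl)propane-1,3-diol derivatives in hydrolysis as it does in acylation, so hydrolysis of diacetate 7 should leave the (S)-monoacetate 8.

**Step 1**
Reactants: 1 6-bromovanillin (2-bromo-4-hydroxy-5-methoxybenzaldehyde)
Product: 2 4-(benzyloxy)-2-bromo-5-methoxybenzaldehyde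
Conditions: BnBr, K2CO3, DMF, rt
Reagents that add atoms: benzyl bromide, BrCc1ccccc1
Why: Williamson etherification of the phenoxide should be clean because K2CO3 in DMF deprotonates only the phenol and leaves the aldehyde and the aryl bromide untouched.

**Step 2**
Reactants: 2 4-(benzyloxy)-2-bromo-5-methoxybenzaldehyde; 3 diethyl malonate
Product: 4 diethyl 2-[4-(benzyloxy)-2-bromo-5-methoxybenzylidene]malonate
Conditions: piperidine (cat.), AcOH (cat.), toluene, reflux, Dean–Stark
Reagents that add atoms: none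
Why: Knoevenagel condensation with azeotropic removal of water should drive the ortho-substituted, electron-rich aldehyde fully to the arylidenemalonate.

**Step 3**
Reactants: 4 diethyl 2-[4-(benzyloxy)-2-bromo-5-methoxybenzylidene]malonate
Product: 5 diethyl 2-[4-(benzyloxy)-2-bromo-5-methoxybenzyl]malonate
Conditions: NaBH4, EtOH, 0 °C
Reagents that add atoms: none
Why: Conjugate reduction (1,4-hydride addition) of the doubly activated alkene by NaBH4 should be much faster than ester reduction and, unlike catalytic hydrogenation, spares the aryl bromide and the benzyl ether.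

**Step 4**
Reactants: 5 diethyl 2-[4-(benzyloxy)-2-bromo-5-methoxybenzyl]malonate
Product: 6 2-[4-(benzyloxy)-2-bromo-5-methoxybenzyl]propane-1,3-diol
Conditions: LiAlH4, THF, 0 °C → rt
Reagents that add atoms: none
Why: Ester reduction with LiAlH4 at or below room temperature should give the prochiral 1,3-diol without touching the aryl C–Br bond or the benzyl ether.

**Step 5**
Reactants: 6 2-[4-(benzyloxy)-2-bromo-5-methoxybenzyl]propane-1,3-diol
Product: 7 2-[4-(benzyloxy)-2-bromo-5-methoxybenzyl]propane-1,3-diyl diacetate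
Conditions: Ac2O, pyridine, DMAP (cat.), CH2Cl2, rt
Reagents that add atoms: acetic anhydride, CC(=O)OC(C)=O
Why: DMAP-catalysed acylation of both primary hydroxyl groups should be complete and gives the prochiral diacetate that the enzyme needs.

**Step 6**
Reactants: 7 2-[4-(benzyloxy)-2-bromo-5-methoxybenzyl]propane-1,3-diyl diacetate
Product: 8 (2S)-2-[4-(benzyloxy)-2-bromo-5-methoxybenzyl]-3-hydroxypropyl acetate
Conditions: lipase PS (Burkholderia cepacia), 0.1 M phosphate buffer pH 7/i-Pr2O, rt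
Reagents that add atoms: none
Why: Enzymatic desymmetrization by enantiotopic-group-selective ester hydrolysis should cleave only the pro-R acetate, which sets the future C3 centre as the (S)-monoacetate, while any slower second hydrolysis consumes mainly the minor enantiomer.

**Step 7**
Reactants: 8 (2S)-2-[4-(benzyloxy)-2-bromo-5-methoxybenzyl]-3-hydroxypropyl acetate
Product: 9 (2R)-2-[4-(benzyloxy)-2-bromo-5-methoxybenzyl]-3-[(tert-butyldiphenylsilyl)oxy]propyl acetate
Conditions: TBDPSCl, imidazole, CH2Cl2, 0 °C → rt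
Reagents that add atoms: tert-butyl(chloro)diphenylsilane, CC(C)(C)[Si](Cl)(c1ccccc1)c1ccccc1
Why: Silylation of the primary alcohol should outrun acyl migration, and the TBDPS group is chosen because it resists O-to-O silyl migration in step 8 and Lewis acid in step 13 better than a TBS group would.

**Step 8**
Reactants: 9 (2R)-2-[4-(benzyloxy)-2-bromo-5-methoxybenzyl]-3-[(tert-butyldiphenylsilyl)oxy]propyl acetate
Product: 10 (2R)-2-[4-(benzyloxy)-2-bromo-5-methoxybenzyl]-3-[(tert-butyldiphenylsilyl)oxy]propan-1-ol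
Conditions: K2CO3 (cat.), MeOH, 0 °C → rt
Reagents that add atoms: none
Why: Base-catalysed transesterification (methanolysis of the acetate) should free the former acetate arm while the TBDPS ether stays in place, so the stereocentre is untouched.

**Step 9**
Reactants: 10 (2R)-2-[4-(benzyloxy)-2-bromo-5-methoxybenzyl]-3-[(tert-butyldiphenylsilyl)oxy]propan-1-ol
Product: 11 (2S)-2-[4-(benzyloxy)-2-bromo-5-methoxybenzyl]-3-[(tert-butyldiphenylsilyl)oxy]propanal
Conditions: TEMPO (cat.), PhI(OAc)2, CH2Cl2, rt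
Reagents that add atoms: none
Why: Oxoammonium (TEMPO/PhI(OAc)2) oxidation of the primary alcohol should stop at the aldehyde under weakly acidic conditions that do not enolize the α-stereocentre.

**Step 10**
Reactants: 11 (2S)-2-[4-(benzyloxy)-2-bromo-5-methoxybenzyl]-3-[(tert-butyldiphenylsilyl)oxy]propanal
Product: 12 tert-butyl{[(2R,3Z)-2-[4-(benzyloxy)-2-bromo-5-methoxybenzyl]-5-(trimethylsilyl)pent-3-en-1-yl]oxy}diphenylsilane
Conditions: Ph3PCH3Br, n-BuLi, THF, 0 °C; Me3SiCH2I, rt; n-BuLi, −78 °C; then 11, −78 °C → rt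
Reagents that add atoms: methyltriphenylphosphonium bromide, C[P+](c1ccccc1)(c1ccccc1)c1ccccc1.[Br-]; (iodomethyl)trimethylsilane, C[Si](C)(C)CI
Why: Wittig olefination with the unstabilized β-silyl ylide Ph3P=CHCH2SiMe3, made in the flask, should add to the aldehyde at −78 °C faster than it enolizes it and give mainly the Z-allylsilane, whose geometry is not decisive later.

**Step 11**
Reactants: 13 syringaldehyde (4-hydroxy-3,5-dimethoxybenzaldehyde)
Product: 14 4-(benzyloxy)-3,5-dimethoxybenzaldehyde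
Conditions: BnBr, K2CO3, DMF, rt
Reagents that add atoms: benzyl bromide, BrCc1ccccc1
Why: Williamson etherification of the hindered but acidic phenol should proceed cleanly in DMF, with the aldehyde inert to K2CO3.

**Step 12**
Reactants: 12 tert-butyl{[(2R,3Z)-2-[4-(benzyloxy)-2-bromo-5-methoxybenzyl]-5-(trimethylsilyl)pent-3-en-1-yl]oxy}diphenylsilane; 14 4-(benzyloxy)-3,5-dimethoxybenzaldehyde
Product: 16 [5-(benzyloxy)-2-[(2R,3Z)-2-{[(tert-butyldiphenylsilyl)oxy]methyl}-5-(trimethylsilyl)pent-3-en-1-yl]-4-methoxyphenyl][4-(benzyloxy)-3,5-dimethoxyphenyl]methanol (both carbinol epimers), via aryllithium 15 (not isolated)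
Conditions: n-BuLi, THF, −78 °C; then 14, −78 → 0 °C; then H2O
Reagents that add atoms: none
Why: Bromine–lithium exchange at −78 °C should be faster than any deprotonation, and 1,2-addition of the aryllithium to the non-enolizable aldehyde gives the diarylmethanol as both epimers, which is acceptable because this centre is ionized in step 13.

**Step 13**
Reactants: 16 [5-(benzyloxy)-2-[(2R,3Z)-2-{[(tert-butyldiphenylsilyl)oxy]methyl}-5-(trimethylsilyl)pent-3-en-1-yl]-4-methoxyphenyl][4-(benzyloxy)-3,5-dimethoxyphenyl]methanol (both carbinol epimers)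
Product: 18 (1S,2R,3R)-7-(benzyloxy)-1-[4-(benzyloxy)-3,5-dimethoxyphenyl]-3-{[(tert-butyldiphenylsilyl)oxy]methyl}-6-methoxy-2-vinyl-1,2,3,4-tetrahydronaphthalene, via diarylmethyl cation 17 (not isolated)
Conditions: InCl3 (10 mol %), CH2Cl2, 0 °C → rt
Reagents that add atoms: none
Why: InCl3 should ionize either epimer of 16 to the diarylmethyl cation 17, which is stabilized by the para C6 methoxy group of ring A and by the 4-benzyloxy-3,5-dimethoxyphenyl ring, after which the γ-carbon of the allylsilane (future C2) bonds to C1 and the resulting β-silyl cation loses Me3Si to leave the C2 vinyl group. The closest known reaction type is the Lewis-acid allylation of benzhydrols with allylsilanes (Hosomi–Sakurai-type SE2′ substitution), here in its intramolecular cation–olefin form. Ring B closes in a 6-exo mode with respect to the alkene, because only its γ-carbon enters the ring, through a chair-like transition state. C2 is controlled by the C3 centre, whose silyloxymethyl group sits equatorial and places the alkenyl residue on the adjacent carbon equatorial as well (2,3-trans). C1 is controlled by the same chair together with allylic strain in the cation, which turns the aryl group away from the ortho CH2 of the tether so that it ends pseudo-equatorial (1,2-trans), giving the (1S,2R,3R) isomer. The step needs only diastereoselectivity, which the single pre-set C3 centre secures, since both carbinol epimers converge on one planar cation, the alkene geometry does not decide the outcome and loss of silicon makes the closure irreversible.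

**Step 14**
Reactants: 18 (1S,2R,3R)-7-(benzyloxy)-1-[4-(benzyloxy)-3,5-dimethoxyphenyl]-3-{[(tert-butyldiphenylsilyl)oxy]methyl}-6-methoxy-2-vinyl-1,2,3,4-tetrahydronaphthalene
Product: 20 [(1S,2R,3R)-7-(benzyloxy)-1-[4-(benzyloxy)-3,5-dimethoxyphenyl]-3-{[(tert-butyldiphenylsilyl)oxy]methyl}-6-methoxy-1,2,3,4-tetrahydronaphthalen-2-yl]methanol, via C2 aldehyde 19 (not isolated)
Conditions: K2OsO4·2H2O (cat.), NaIO4, 2,6-lutidine, dioxane/H2O, rt; then NaBH4, MeOH, 0 °C
Reagents that add atoms: sodium periodate, [Na+].[O-]I(=O)(=O)=O (terminal oxidant; the new oxygen atom is delivered through the osmium catalyst)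
Why: Lemieux–Johnson cleavage followed by borohydride reduction in the same pot should turn the vinyl group into the C9′ hydroxymethyl arm without attacking the electron-rich arenes, and the transient aldehyde can only epimerize at C2 toward the all-equatorial isomer already present.

**Step 15**
Reactants: 20 [(1S,2R,3R)-7-(benzyloxy)-1-[4-(benzyloxy)-3,5-dimethoxyphenyl]-3-{[(tert-butyldiphenylsilyl)oxy]methyl}-6-methoxy-1,2,3,4-tetrahydronaphthalen-2-yl]methanol
Product: 21 [(1S,2R,3R)-7-(benzyloxy)-1-[4-(benzyloxy)-3,5-dimethoxyphenyl]-6-methoxy-1,2,3,4-tetrahydronaphthalene-2,3-diyl]dimethanol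
Conditions: TBAF, THF, rt
Reagents that add atoms: none
Why: Fluoride-induced desilylation should remove the primary TBDPS ether selectively, since the benzyl ethers and the free alcohol are inert to TBAF.

**Step 16**
Reactants: 21 [(1S,2R,3R)-7-(benzyloxy)-1-[4-(benzyloxy)-3,5-dimethoxyphenyl]-6-methoxy-1,2,3,4-tetrahydronaphthalene-2,3-diyl]dimethanol
Product: 22 [(1S,2R,3R)-7-(benzyloxy)-1-[4-(benzyloxy)-3,5-dimethoxyphenyl]-6-methoxy-1,2,3,4-tetrahydronaphthalene-2,3-diyl]bis(methylene) diacetate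
Conditions: Ac2O, pyridine, DMAP (cat.), CH2Cl2, rt
Reagents that add atoms: acetic anhydride, CC(=O)OC(C)=O
Why: DMAP-catalysed acetylation should esterify both primary alcohols while the phenols are still masked as benzyl ethers, so no phenolic acetate can form.

**Step 17**
Reactants: 22 [(1S,2R,3R)-7-(benzyloxy)-1-[4-(benzyloxy)-3,5-dimethoxyphenyl]-6-methoxy-1,2,3,4-tetrahydronaphthalene-2,3-diyl]bis(methylene) diacetate
Product: 23 [(1S,2R,3R)-7-hydroxy-1-(4-hydroxy-3,5-dimethoxyphenyl)-6-methoxy-1,2,3,4-tetrahydronaphthalene-2,3-diyl]bis(methylene) diacetate (CNP0265800.1)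
Conditions: H2 (1 atm), 10% Pd/C, EtOAc/EtOH, rt
Reagents that add atoms: none
Why: Catalytic hydrogenolysis of the two aryl benzyl ethers should free both phenols while the alkyl acetates and the C1 diarylmethine, which bears no C–O bond, are unaffected.

**Compound list**

1 | 6-bromovanillin (2-bromo-4-hydroxy-5-methoxybenzaldehyde) | COc1cc(C=O)c(Br)cc1O | starting material
2 | 4-(benzyloxy)-2-bromo-5-methoxybenzaldehyde | COc1cc(C=O)c(Br)cc1OCc1ccccc1 | intermediate
3 | diethyl malonate | CCOC(=O)CC(=O)OCC | starting material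
4 | diethyl 2-[4-(benzyloxy)-2-bromo-5-methoxybenzylidene]malonate | COc1cc(C=C(C(=O)OCC)C(=O)OCC)c(Br)cc1OCc1ccccc1 | intermediate
5 | diethyl 2-[4-(benzyloxy)-2-bromo-5-methoxybenzyl]malonate | COc1cc(CC(C(=O)OCC)C(=O)OCC)c(Br)cc1OCc1ccccc1 | intermediate
6 | 2-[4-(benzyloxy)-2-bromo-5-methoxybenzyl]propane-1,3-diol | COc1cc(CC(CO)CO)c(Br)cc1OCc1ccccc1 | intermediate
7 | 2-[4-(benzyloxy)-2-bromo-5-methoxybenzyl]propane-1,3-diyl diacetate | COc1cc(CC(COC(C)=O)COC(C)=O)c(Br)cc1OCc1ccccc1 | intermediate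
8 | (2S)-2-[4-(benzyloxy)-2-bromo-5-methoxybenzyl]-3-hydroxypropyl acetate | COc1cc(C[C@@H](CO)COC(C)=O)c(Br)cc1OCc1ccccc1 | intermediate
9 | (2R)-2-[4-(benzyloxy)-2-bromo-5-methoxybenzyl]-3-[(tert-butyldiphenylsilyl)oxy]propyl acetate | COc1cc(C[C@@H](CO[Si](c2ccccc2)(c2ccccc2)C(C)(C)C)COC(C)=O)c(Br)cc1OCc1ccccc1 | intermediate
10 | (2R)-2-[4-(benzyloxy)-2-bromo-5-methoxybenzyl]-3-[(tert-butyldiphenylsilyl)oxy]propan-1-ol | COc1cc(C[C@@H](CO[Si](c2ccccc2)(c2ccccc2)C(C)(C)C)CO)c(Br)cc1OCc1ccccc1 | intermediate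
11 | (2S)-2-[4-(benzyloxy)-2-bromo-5-methoxybenzyl]-3-[(tert-butyldiphenylsilyl)oxy]propanal | COc1cc(C[C@@H](CO[Si](c2ccccc2)(c2ccccc2)C(C)(C)C)C=O)c(Br)cc1OCc1ccccc1 | intermediate
12 | tert-butyl{[(2R,3Z)-2-[4-(benzyloxy)-2-bromo-5-methoxybenzyl]-5-(trimethylsilyl)pent-3-en-1-yl]oxy}diphenylsilane | COc1cc(C[C@@H](CO[Si](c2ccccc2)(c2ccccc2)C(C)(C)C)/C=C\C[Si](C)(C)C)c(Br)cc1OCc1ccccc1 | intermediate
13 | syringaldehyde (4-hydroxy-3,5-dimethoxybenzaldehyde) | COc1cc(C=O)cc(OC)c1O | starting material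
14 | 4-(benzyloxy)-3,5-dimethoxybenzaldehyde | COc1cc(C=O)cc(OC)c1OCc1ccccc1 | intermediate
15 | aryllithium from 12 (lithium in place of bromine) | COc1cc(C[C@@H](CO[Si](c2ccccc2)(c2ccccc2)C(C)(C)C)/C=C\C[Si](C)(C)C)c([Li])cc1OCc1ccccc1 | intermediate
16 | [5-(benzyloxy)-2-[(2R,3Z)-2-{[(tert-butyldiphenylsilyl)oxy]methyl}-5-(trimethylsilyl)pent-3-en-1-yl]-4-methoxyphenyl][4-(benzyloxy)-3,5-dimethoxyphenyl]methanol (both carbinol epimers) | COc1cc(C[C@@H](CO[Si](c2ccccc2)(c2ccccc2)C(C)(C)C)/C=C\C[Si](C)(C)C)c(cc1OCc1ccccc1)C(O)c1cc(OC)c(OCc2ccccc2)c(OC)c1 | intermediate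
17 | diarylmethyl cation from 16 | COc1cc(C[C@@H](CO[Si](c2ccccc2)(c2ccccc2)C(C)(C)C)/C=C\C[Si](C)(C)C)c(cc1OCc1ccccc1)[CH+]c1cc(OC)c(OCc2ccccc2)c(OC)c1 | intermediate
18 | (1S,2R,3R)-7-(benzyloxy)-1-[4-(benzyloxy)-3,5-dimethoxyphenyl]-3-{[(tert-butyldiphenylsilyl)oxy]methyl}-6-methoxy-2-vinyl-1,2,3,4-tetrahydronaphthalene | COc1cc2c(cc1OCc1ccccc1)[C@H](c1cc(OC)c(OCc3ccccc3)c(OC)c1)[C@@H](C=C)[C@H](CO[Si](c1ccccc1)(c1ccccc1)C(C)(C)C)C2 | intermediate
19 | (1S,2R,3R)-7-(benzyloxy)-1-[4-(benzyloxy)-3,5-dimethoxyphenyl]-3-{[(tert-butyldiphenylsilyl)oxy]methyl}-6-methoxy-1,2,3,4-tetrahydronaphthalene-2-carbaldehyde | COc1cc2c(cc1OCc1ccccc1)[C@H](c1cc(OC)c(OCc3ccccc3)c(OC)c1)[C@@H](C=O)[C@H](CO[Si](c1ccccc1)(c1ccccc1)C(C)(C)C)C2 | intermediate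
20 | [(1S,2R,3R)-7-(benzyloxy)-1-[4-(benzyloxy)-3,5-dimethoxyphenyl]-3-{[(tert-butyldiphenylsilyl)oxy]methyl}-6-methoxy-1,2,3,4-tetrahydronaphthalen-2-yl]methanol | COc1cc2c(cc1OCc1ccccc1)[C@H](c1cc(OC)c(OCc3ccccc3)c(OC)c1)[C@@H](CO)[C@H](CO[Si](c1ccccc1)(c1ccccc1)C(C)(C)C)C2 | intermediate
21 | [(1S,2R,3R)-7-(benzyloxy)-1-[4-(benzyloxy)-3,5-dimethoxyphenyl]-6-methoxy-1,2,3,4-tetrahydronaphthalene-2,3-diyl]dimethanol | COc1cc2c(cc1OCc1ccccc1)[C@H](c1cc(OC)c(OCc3ccccc3)c(OC)c1)[C@@H](CO)[C@H](CO)C2 | intermediate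
22 | [(1S,2R,3R)-7-(benzyloxy)-1-[4-(benzyloxy)-3,5-dimethoxyphenyl]-6-methoxy-1,2,3,4-tetrahydronaphthalene-2,3-diyl]bis(methylene) diacetate | COc1cc2c(cc1OCc1ccccc1)[C@H](c1cc(OC)c(OCc3ccccc3)c(OC)c1)[C@@H](COC(C)=O)[C@H](COC(C)=O)C2 | intermediate
23 | [(1S,2R,3R)-7-hydroxy-1-(4-hydroxy-3,5-dimethoxyphenyl)-6-methoxy-1,2,3,4-tetrahydronaphthalene-2,3-diyl]bis(methylene) diacetate | COc1cc2c(cc1O)[C@H](c1cc(OC)c(O)c(OC)c1)[C@@H](COC(C)=O)[C@H](COC(C)=O)C2 | target

**Step count.** Total: 17 steps. Longest linear sequence: 16 steps (steps 1–10 and 12–17, from 6-bromovanillin); step 11 is the one-step side branch.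

**Steps most likely to fail**

Step 13. The allylsilane may be protodesilylated by adventitious acid before the C1–C2 bond forms, or the facial control at C1 may be poor. The fallback sets out from 12 and moves the aryl group to a later bond-forming event. Bromine–lithium exchange (n-BuLi, THF, −78 °C, through 15) and a DMF quench would give 5-(benzyloxy)-2-[(2R,3Z)-2-{[(tert-butyldiphenylsilyl)oxy]methyl}-5-(trimethylsilyl)pent-3-en-1-yl]-4-methoxybenzaldehyde F1. An intramolecular Hosomi–Sakurai addition to this aldehyde (BF3·OEt2, CH2Cl2, −78 °C) should close ring B to (2S,3R)-7-(benzyloxy)-3-{[(tert-butyldiphenylsilyl)oxy]methyl}-6-methoxy-2-vinyl-1,2,3,4-tetrahydronaphthalen-1-ol F2, 2,3-trans through the same chair and as both C1 epimers. Acid-mediated Friedel–Crafts arylation with 2,6-dimethoxyphenol would then pass through the C1 benzylic cation of F2 F3; the phenol should attack through its position para to OH and trans to the C2 vinyl group, giving 4-[(1S,2R,3R)-7-(benzyloxy)-3-{[(tert-butyldiphenylsilyl)oxy]methyl}-6-methoxy-2-vinyl-1,2,3,4-tetrahydronaphthalen-1-yl]-2,6-dimethoxyphenol F4. Benzylation (BnBr, K2CO3, DMF) brings the material back to the route at 18.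

Step 6. Discrimination between the two enantiotopic acetates may be incomplete, or acyl migration in the aqueous medium may lower the enantiomeric purity that all later centres inherit. The fallback sets out from 6 and uses the enzyme in the acylation mode in organic solvent, oxidizing the arm that stays free. Lipase PS with vinyl acetate in i-Pr2O should give (2R)-2-[4-(benzyloxy)-2-bromo-5-methoxybenzyl]-3-hydroxypropyl acetate F5. TEMPO/PhI(OAc)2 oxidation would give (2S)-2-[4-(benzyloxy)-2-bromo-5-methoxybenzyl]-3-oxopropyl acetate F6. The Wittig reaction of step 10 at −78 °C would give (2R,3Z)-2-[4-(benzyloxy)-2-bromo-5-methoxybenzyl]-5-(trimethylsilyl)pent-3-en-1-yl acetate F7. Methanolysis (K2CO3, MeOH) would give (2R,3Z)-2-[4-(benzyloxy)-2-bromo-5-methoxybenzyl]-5-(trimethylsilyl)pent-3-en-1-ol F8, and silylation (TBDPSCl, imidazole) comes back to the route at 12.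

Step 10. The basic ylide may enolize the α-branched aldehyde, which would epimerize C3 or eliminate the β-silyloxy group. The fallback sets out from 11 and builds the allylsilane without a basic reagent. Takai olefination (CrCl2, CHI3, THF, 0 °C) should give tert-butyl{[(2R,3E)-2-[4-(benzyloxy)-2-bromo-5-methoxybenzyl]-4-iodobut-3-en-1-yl]oxy}diphenylsilane F9. Kumada coupling with Me3SiCH2MgCl under Pd(PPh3)4 catalysis, in which the vinyl C–I bond should react far faster than the hindered electron-rich aryl C–Br bond, would give tert-butyl{[(2R,3E)-2-[4-(benzyloxy)-2-bromo-5-methoxybenzyl]-5-(trimethylsilyl)pent-3-en-1-yl]oxy}diphenylsilane F10. Bromine–lithium exchange as in step 12 would give the E-configured aryllithium F11, and addition to 14 the E-configured diarylmethanol F12. Under the conditions of step 13 this ionizes to the E-configured diarylmethyl cation F13 and should close to the same tetralin, because the alkene geometry does not decide the outcome; the fallback comes back to the route at 18.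

**Further compounds**

F1 | step 13 | 5-(benzyloxy)-2-[(2R,3Z)-2-{[(tert-butyldiphenylsilyl)oxy]methyl}-5-(trimethylsilyl)pent-3-en-1-yl]-4-methoxybenzaldehyde | COc1cc(C[C@@H](CO[Si](c2ccccc2)(c2ccccc2)C(C)(C)C)/C=C\C[Si](C)(C)C)c(C=O)cc1OCc1ccccc1
F2 | step 13 | (2S,3R)-7-(benzyloxy)-3-{[(tert-butyldiphenylsilyl)oxy]methyl}-6-methoxy-2-vinyl-1,2,3,4-tetrahydronaphthalen-1-ol (both C1 epimers) | COc1cc2c(cc1OCc1ccccc1)C(O)[C@@H](C=C)[C@H](CO[Si](c1ccccc1)(c1ccccc1)C(C)(C)C)C2
F3 | step 13 | C1 benzylic cation of F2 | COc1cc2c(cc1OCc1ccccc1)[CH+][C@@H](C=C)[C@H](CO[Si](c1ccccc1)(c1ccccc1)C(C)(C)C)C2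
F4 | step 13 | 4-[(1S,2R,3R)-7-(benzyloxy)-3-{[(tert-butyldiphenylsilyl)oxy]methyl}-6-methoxy-2-vinyl-1,2,3,4-tetrahydronaphthalen-1-yl]-2,6-dimethoxyphenol | COc1cc2c(cc1OCc1ccccc1)[C@H](c1cc(OC)c(O)c(OC)c1)[C@@H](C=C)[C@H](CO[Si](c1ccccc1)(c1ccccc1)C(C)(C)C)C2
F5 | step 6 | (2R)-2-[4-(benzyloxy)-2-bromo-5-methoxybenzyl]-3-hydroxypropyl acetate | COc1cc(C[C@H](CO)COC(C)=O)c(Br)cc1OCc1ccccc1
F6 | step 6 | (2S)-2-[4-(benzyloxy)-2-bromo-5-methoxybenzyl]-3-oxopropyl acetate | COc1cc(C[C@@H](COC(C)=O)C=O)c(Br)cc1OCc1ccccc1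
F7 | step 6 | (2R,3Z)-2-[4-(benzyloxy)-2-bromo-5-methoxybenzyl]-5-(trimethylsilyl)pent-3-en-1-yl acetate | COc1cc(C[C@@H](COC(C)=O)/C=C\C[Si](C)(C)C)c(Br)cc1OCc1ccccc1
F8 | step 6 | (2R,3Z)-2-[4-(benzyloxy)-2-bromo-5-methoxybenzyl]-5-(trimethylsilyl)pent-3-en-1-ol | COc1cc(C[C@@H](CO)/C=C\C[Si](C)(C)C)c(Br)cc1OCc1ccccc1
F9 | step 10 | tert-butyl{[(2R,3E)-2-[4-(benzyloxy)-2-bromo-5-methoxybenzyl]-4-iodobut-3-en-1-yl]oxy}diphenylsilane | COc1cc(C[C@@H](CO[Si](c2ccccc2)(c2ccccc2)C(C)(C)C)/C=C/I)c(Br)cc1OCc1ccccc1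
F10 | step 10 | tert-butyl{[(2R,3E)-2-[4-(benzyloxy)-2-bromo-5-methoxybenzyl]-5-(trimethylsilyl)pent-3-en-1-yl]oxy}diphenylsilane | COc1cc(C[C@@H](CO[Si](c2ccccc2)(c2ccccc2)C(C)(C)C)/C=C/C[Si](C)(C)C)c(Br)cc1OCc1ccccc1
F11 | step 10 | E-configured aryllithium from F10 | COc1cc(C[C@@H](CO[Si](c2ccccc2)(c2ccccc2)C(C)(C)C)/C=C/C[Si](C)(C)C)c([Li])cc1OCc1ccccc1
F12 | step 10 | [5-(benzyloxy)-2-[(2R,3E)-2-{[(tert-butyldiphenylsilyl)oxy]methyl}-5-(trimethylsilyl)pent-3-en-1-yl]-4-methoxyphenyl][4-(benzyloxy)-3,5-dimethoxyphenyl]methanol (both carbinol epimers) | COc1cc(C[C@@H](CO[Si](c2ccccc2)(c2ccccc2)C(C)(C)C)/C=C/C[Si](C)(C)C)c(cc1OCc1ccccc1)C(O)c1cc(OC)c(OCc2ccccc2)c(OC)c1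
F13 | step 10 | E-configured diarylmethyl cation from F12 | COc1cc(C[C@@H](CO[Si](c2ccccc2)(c2ccccc2)C(C)(C)C)/C=C/C[Si](C)(C)C)c(cc1OCc1ccccc1)[CH+]c1cc(OC)c(OCc2ccccc2)c(OC)c1
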